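Start from slowness: at the charges the target route consumes starting material more slowly than the dimer route, so ask how thin the starting material must be before the two routes tie.

    starting material + reagent ⇌ target + released group (K1 = 0.365, k1 = 0.936 /M/h)
    2 starting material → homo dimer (k2 = 11.4 /M/h)

| flask | starting material | reagent | remark | time |
|---|---|---|---|---|
| east | 0.050 M | 0.150 M | one stirred flow tank at steady state, fed with the mixture as stated, mean residence time 8.0 h |  |
| north | 0.050 M | 0.150 M (fed, over 6.40 h) | a stirred flask in which reagent is dosed at a steady rate over 6.40 h without added volume, worked up at 8.0 h | 8.0 h |
| south | 0.050 M (fed, over 6.40 h) | 0.150 M | all but starting material at the start; starting material goes in evenly over 6.40 h, the run ends at 8.0 h | 8.0 h |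
| south-west | 0.050 M | 0.150 M | a closed flask charged with all of it at once and left for 8.0 h | 8.0 h |

- a species is counted by the starting material in it: one homo dimer counts as two
- for a step with 2 of a species take k times the square, and two of it per event
- the stated concentrations are those of everything mixed, before any reaction; amounts are the same in each set-up
- the feed brings no volume worth counting
- run time (north): 8.0 h

- the set-up with the highest amount of target at the outlet or at the end, in percent of the starting material put in ("none" if the first two lie within 2 percentage points) (east / north / south / south-west / none)
- amount of target at the outlet or at the end, in percent of the starting material put in, east
- amount of target at the outlet or at the end, in percent of the starting material put in, north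
- amount of target at the outlet or at the end, in percent of the starting material put in, south
- amount of target at the outlet or at the end, in percent of the starting material put in, south-west

Take the even split as the zero of the scale, and hold reagent at its charge. Define the tie level as the concentration of starting material at which both routes consume it equally, which is the target constant times reagent, over double the dimer constant: 0.006158 M. At any level, the target's share of what reacts is the tie level over the tie level plus that level, so half at the tie. Tie level over level is the selectivity factor.

Reckon east by two ways. Solve the tank balance for starting material.

Level in east: 0.01173 M

First way, share times conversion: 26.3%

Second way, target's own balance with the back step: 21.6%

The two ways part. In east, at the first figure, the back step returns 27.0% of the forward flow, and the first way dropped it. So the first way cheats; commit to the second.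

Now set the feed in south equal to the loss.

Level in south: 0.01569 M

Share in south: 28.2%

Share in north, full reagent against the charged level: 11.0%

Forward share in south-west, integrated down from the charge, at most: 27.2%

Rank south first and north last, though south's lead over south-west is thin in these forward figures.

The forecast names south, with east 21%, north 10.5%, south 26.5% and south-west 21%. Its ground: “feeding starting material slowly into all the reagent keeps its concentration low and favours target”. It sits below my figures for east and south.

The simulation gives south: east 21.0%, north 8.95%, south 23.9%, south-west 20.2%. The forecast's pick stands, and its figures lie within tolerance. In south, starting material peaks at 0.0159 M, 2.58 times the tie level. Strike the dimer route in south and the target rises by 17 percentage points. Strike the back step in south and it rises by 1.7 points, which is less. Carry the tie level to a neighbour of north with 0.037 M of reagent. There it falls to 0.001519 M, and the share at the charged level is 2.95%. That neighbour gives 2.56%.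

Its constants come from no measurement; no experiment stands behind them.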